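Ring letters: A = trimethylcyclohexane, B = cyclopentane, C = epoxycyclohexane, D = hydroxylactam. Ring A is disconnected at its CH2–CH(CH3) bond beside the A/B fusion methine. This gives seco-A diene 34, with isopropenyl on the fusion methine and 2-methylbut-3-enyl on the quaternary fusion carbon. It is closed by metathesis plus radical hydrogenation in one flask.
Enabling feature: ring A is a pure hydrocarbon ring trans-fused to ring B, so its two branches on the B-ring bond CH–C(CH3) are diequatorial and gauche. Its only axial group is the angular methyl, which makes the equatorial (natural) secondary methyl the thermodynamic one.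
Ring D comes from nitrile hydration followed by addition of the amide N to the benzyl ketone. The 13-membered paracyclophane comes from C-alkylation of a β-ketonitrile by the aryl chloromethyl ketone.
The oxirane is made on ring C by bromohydrin formation and closure. Rings B and C form together in an endo intramolecular Diels–Alder reaction of an (E)-enal with an (E,Z)-diene.
The acyclic chain takes three contiguous stereocentres from an (R)-butenolide template (cuprate addition, two enolate alkylations), and both ends are grown by Wittig steps. Ring order: B + C, oxirane, macrocycle, D, A.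

Key step: step 27

Assumption: the carbinolamide carbon of ring D and the enol geometry equilibrate (ring–chain and keto–enol tautomerism) and are fixed thermodynamically by the cyclophane, and both enantiomers of 5-(hydroxymethyl)furan-2(5H)-one are taken as purchasable.

Step 1
Reactants: 1 methyl (S)-3-hydroxy-2-methylpropanoate
Product: 2 methyl (S)-3-[(tert-butyldimethylsilyl)oxy]-2-methylpropanoate
Conditions: TBSCl, imidazole, DMF, 23 °C
Reagents that add atoms: tert-butyldimethylsilyl chloride, CC(C)(C)[Si](C)(C)Cl
Why: Silyl ether protection of the primary alcohol, which does not touch the stereocentre that becomes the remote methyl carbon of ring A.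

Step 2
Reactants: 2 methyl (S)-3-[(tert-butyldimethylsilyl)oxy]-2-methylpropanoate
Product: 3 (S)-3-[(tert-butyldimethylsilyl)oxy]-2-methylpropanal
Conditions: iBu2AlH, CH2Cl2, −78 °C
Reagents that add atoms: none
Why: Half-reduction of the ester with iBu2AlH stops at the aluminium hemiacetal at low temperature, and the α-stereocentre holds because the aldehyde is used at once.

Step 3
Reactants: 3 (S)-3-[(tert-butyldimethylsilyl)oxy]-2-methylpropanal
Product: 4 (R)-tert-butyldimethyl[(2-methylbut-3-en-1-yl)oxy]silane
Conditions: Ph3PCH3Br, KN(SiMe3)2, THF, −78 to 0 °C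
Reagents that add atoms: methyltriphenylphosphonium bromide, C[P+](c1ccccc1)(c1ccccc1)c1ccccc1.[Br-]
Why: Wittig methylenation turns the aldehyde into the terminal alkene needed later for metathesis without epimerisation.

Step 4
Reactants: 4 (R)-tert-butyldimethyl[(2-methylbut-3-en-1-yl)oxy]silane
Product: 5 (R)-2-methylbut-3-en-1-ol
Conditions: Bu4NF, THF, 23 °C
Reagents that add atoms: none
Why: Fluoride-induced desilylation frees the primary alcohol.

Step 5
Reactants: 6 2-(4-iodophenyl)acetic acid
Product: 7 2-(4-iodophenyl)-N-methoxy-N-methylacetamide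
Conditions: MeNHOMe·HCl, EDC·HCl, Et3N, CH2Cl2, 23 °C
Reagents that add atoms: N,O-dimethylhydroxylamine hydrochloride, CNOC.Cl
Why: Carbodiimide amide coupling installs the N-methoxy-N-methylamide, which stays inert until it is turned into the chloromethyl ketone.

Step 6
Reactants: 7 2-(4-iodophenyl)-N-methoxy-N-methylacetamide
Product: 9 {4-[2-(methoxy(methyl)amino)-2-oxoethyl]phenyl}(2,4,6-trimethoxyphenyl)iodonium tosylate, via hydroxy(tosyloxy)iodane 8 (not isolated)
Conditions: mCPBA, TsOH·H2O, MeCN, 77 °C; then 1,3,5-trimethoxybenzene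
Reagents that add atoms: p-toluenesulfonic acid monohydrate, Cc1ccc(cc1)S(=O)(=O)O.O; 1,3,5-trimethoxybenzene, COc1cc(OC)cc(OC)c1
Why: One-pot oxidation of the aryl iodide to trivalent iodine and electrophilic aromatic substitution on trimethoxybenzene gives an unsymmetrical diaryliodonium salt whose electron-rich aryl group acts as the non-transferred ligand.

Step 7
Reactants: 10 (R)-5-(hydroxymethyl)furan-2(5H)-one
Product: 11 (R)-5-{[(tert-butyldimethylsilyl)oxy]methyl}furan-2(5H)-one
Conditions: TBSCl, imidazole, DMF, 23 °C
Reagents that add atoms: tert-butyldimethylsilyl chloride, CC(C)(C)[Si](C)(C)Cl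
Why: Silyl ether protection gives a bulky group on the carbon that becomes the aryloxy-bearing carbon of ring B.

Step 8
Reactants: 11 (R)-5-{[(tert-butyldimethylsilyl)oxy]methyl}furan-2(5H)-one
Product: 12 (4S,5R)-5-{[(tert-butyldimethylsilyl)oxy]methyl}-4-(prop-1-en-2-yl)dihydrofuran-2(3H)-one
Conditions: CH2=C(CH3)MgBr, CuBr·SMe2, THF/Me2S, −78 °C
Reagents that add atoms: isopropenylmagnesium bromide, C=C(C)[Mg]Br
Why: Organocuprate 1,4-addition to the butenolide, in which the nucleophile enters anti to the silyloxymethyl group and so sets the future A/B fusion methine.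

Step 9
Reactants: 12 (4S,5R)-5-{[(tert-butyldimethylsilyl)oxy]methyl}-4-(prop-1-en-2-yl)dihydrofuran-2(3H)-one
Product: 13 (3R,4S,5R)-5-{[(tert-butyldimethylsilyl)oxy]methyl}-3-methyl-4-(prop-1-en-2-yl)dihydrofuran-2(3H)-one
Conditions: iPr2NLi, THF, −78 °C; MeI
Reagents that add atoms: iodomethane, CI
Why: Lactone enolate alkylation brings in the future angular methyl, and its first orientation does not matter because this carbon is planarised again in the next step.

Step 10
Reactants: 13 (3R,4S,5R)-5-{[(tert-butyldimethylsilyl)oxy]methyl}-3-methyl-4-(prop-1-en-2-yl)dihydrofuran-2(3H)-one; 5 (R)-2-methylbut-3-en-1-ol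
Product: 15 (3R,4R,5R)-5-{[(tert-butyldimethylsilyl)oxy]methyl}-3-methyl-3-[(2S)-2-methylbut-3-en-1-yl]-4-(prop-1-en-2-yl)dihydrofuran-2(3H)-one, via butenyl triflate 14 (not isolated)
Conditions: 5, Tf2O, 2,6-lutidine, CH2Cl2, −78 °C; 13, iPr2NLi, THF/DMPU, −78 °C, then 14, to −20 °C
Reagents that add atoms: none
Why: Second lactone enolate alkylation with a reactive primary triflate, where the electrophile again enters anti to the isopropenyl group, so the quaternary carbon holds its methyl cis and its butenyl arm trans to that group.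

Step 11
Reactants: 15 quaternary lactone
Product: 16 lactol of 15 (anomer mixture)
Conditions: iBu2AlH, CH2Cl2, −78 °C
Reagents that add atoms: none
Why: Half-reduction of the lactone to the lactol exposes the neopentyl carbonyl carbon at the aldehyde level while the other alkenes and the silyl ether stay untouched.

Step 12
Reactants: 16 lactol of 15
Product: 17 hydroxy (E)-enoate EtO2C–C(CH3)=CH–C(CH3)(butenyl)–CH(isopropenyl)–CH(OH)–CH2OTBS with the configuration of 15
Conditions: Ph3P=C(CH3)CO2Et, PhCO2H (cat.), toluene, 100 °C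
Reagents that add atoms: ethyl 2-(triphenyl-λ5-phosphanylidene)propanoate, CCOC(=O)C(C)=P(c1ccccc1)(c1ccccc1)c1ccccc1
Why: Wittig olefination of the lactol through its open hydroxy aldehyde, in which the stabilised ylide gives the (E)-trisubstituted alkene and frees the secondary alcohol.

Step 13
Reactants: 17 hydroxy (E)-enoate
Product: 18 allylic alcohol diol (CH2OH in place of CO2Et)
Conditions: iBu2AlH (excess), CH2Cl2, −78 °C
Reagents that add atoms: none
Why: 1,2-Reduction of the conjugated ester to the allylic alcohol by iBu2AlH.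

Step 14
Reactants: 18 allylic alcohol diol
Product: 19 hydroxy (E)-enal (CHO in place of CH2OH)
Conditions: MnO2, CH2Cl2, 23 °C
Reagents that add atoms: none
Why: Chemoselective MnO2 oxidation takes only the allylic alcohol and leaves the saturated secondary alcohol.

Step 15
Reactants: 19 hydroxy (E)-enal
Product: 20 (2Z,4E)-dienol CH3–CH=CH–C(CH3)=CH–C(CH3)(butenyl)–CH(isopropenyl)–CH(OH)–CH2OTBS
Conditions: Ph3PCH2CH3Br, NaN(SiMe3)2 (excess), THF, −78 °C
Reagents that add atoms: ethyltriphenylphosphonium bromide, CC[P+](c1ccccc1)(c1ccccc1)c1ccccc1.[Br-]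
Why: Salt-free Wittig reaction of a non-stabilised ylide gives the (Z)-propenyl terminus that later places the ring C methyl trans to the quaternary carbon.

Step 16
Reactants: 20 (2Z,4E)-dienol; 9 aryl(2,4,6-trimethoxyphenyl)iodonium tosylate
Product: 21 aryl ether of 20 (aryl = 4-[2-(methoxy(methyl)amino)-2-oxoethyl]phenyl)
Conditions: KN(SiMe3)2, toluene/THF, 0 °C; then 9, 23 °C
Reagents that add atoms: none
Why: Metal-free O-arylation of the potassium alkoxide by ligand coupling at trivalent iodine forms the aryl ether at room temperature with retention at the carbinol carbon and transfers the less electron-rich aryl group.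

Step 17
Reactants: 21 aryl ether of 20
Product: 22 primary alcohol (CH2OH in place of CH2OTBS)
Conditions: Bu4NF, THF, 0 °C
Reagents that add atoms: none
Why: Fluoride desilylation removes the only silyl group left.

Step 18
Reactants: 22 primary alcohol
Product: 23 α-aryloxy aldehyde
Conditions: Dess–Martin periodinane, NaHCO3, CH2Cl2, 0 °C
Reagents that add atoms: none
Why: Dess–Martin oxidation under buffered, non-basic conditions avoids epimerisation of the α-aryloxy stereocentre.

Step 19
Reactants: 23 α-aryloxy aldehyde
Product: 24 trienal with the (E)-enal O=CH–CH=CH–CH(OAr)–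
Conditions: Ph3P=CHCHO, benzene, 45 °C
Reagents that add atoms: (triphenyl-λ5-phosphanylidene)acetaldehyde, O=CC=P(c1ccccc1)(c1ccccc1)c1ccccc1
Why: Wittig two-carbon homologation with the stabilised formyl ylide gives the (E)-enal dienophile under neutral conditions.

Step 20
Reactants: 24 trienal
Product: 25 trans-fused B/C hydrindene aldehyde (ring B with aryloxy, isopropenyl, methyl and butenyl groups; ring C with formyl, methyl and a trisubstituted alkene)
Conditions: Me2AlCl (2.5 equiv), CH2Cl2, −78 to −20 °C
Reagents that add atoms: none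
Why: Lewis-acid-promoted intramolecular Diels–Alder reaction through the endo (aldehyde under the diene) transition state, which makes the B/C fusion trans and places the formyl group trans to both neighbours; the (Z)-propenyl terminus puts the ring C methyl trans to the quaternary carbon, and the diene face is fixed by the chain stereocentres because the carbinol hydrogen eclipses the enal (allylic 1,3-strain) while the aryloxy, isopropenyl and butenyl groups take outside or pseudo-equatorial sites on the forming cyclopentane.

Step 21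
Reactants: 25 hydrindene aldehyde
Product: 27 epoxy aldehyde, via bromohydrin 26 (not isolated)
Conditions: N-bromosuccinimide, DME/H2O, 0 °C; then K2CO3, MeOH, 0 °C
Reagents that add atoms: water, O
Why: Halohydrin route to the epoxide, in which the most electron-rich, trisubstituted ring C alkene takes Br+ on the face away from the angular methyl, water opens the bromonium ion at the tertiary carbon in the trans-diaxial sense, and displacement of bromide then leaves the oxirane syn to the angular methyl, opposite to what direct peracid attack should give.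

Step 22
Reactants: 27 epoxy aldehyde
Product: 28 β-(trimethylsilyloxy)nitrile (epimers at the new carbinol carbon, which is oxidised later)
Conditions: Me3SiCH2CN, LiOAc (10 mol %), DMF, 0 °C
Reagents that add atoms: (trimethylsilyl)acetonitrile, C[Si](C)(C)CC#N
Why: Lewis-base-catalysed aldol-type cyanomethylation adds the two-carbon nitrile unit to the aldehyde only and leaves the amide and the oxirane alone.

Step 23
Reactants: 28 β-(trimethylsilyloxy)nitrile
Product: 30 β-hydroxynitrile aryl chloromethyl ketone, via silyl ether chloroketone 29 (not isolated)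
Conditions: ICH2Cl, MeLi·LiBr, THF/Et2O, −78 °C; AcOH; then citric acid (cat.), MeOH, 0 °C
Reagents that add atoms: chloroiodomethane, ClCI
Why: Weinreb-type ketone synthesis with chloromethyllithium made by iodine–lithium exchange beside the substrate, where the chelated tetrahedral adduct prevents over-addition and mild methanolysis removes the trimethylsilyl ether.

Step 24
Reactants: 30 β-hydroxynitrile aryl chloromethyl ketone
Product: 31 β-ketonitrile aryl chloromethyl ketone
Conditions: Dess–Martin periodinane, CH2Cl2, 0 °C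
Reagents that add atoms: none
Why: Dess–Martin oxidation creates the acidic β-ketonitrile without base, so nucleophile and electrophile coexist until the next step.

Step 25
Reactants: 31 β-ketonitrile aryl chloromethyl ketone
Product: 32 13-membered paracyclophane 2-cyano-1,4-diketone
Conditions: Cs2CO3, Bu4NI (cat.), MeCN (1 mM, slow addition), 40 °C
Reagents that add atoms: none
Why: Irreversible SN2 macrocyclisation of a soft stabilised enolate on an α-haloketone under high dilution, helped because the acyl and aryloxy groups both project from the same face of the rigid B/C core.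

Step 26
Reactants: 32 paracyclophane 2-cyano-1,4-diketone
Product: 34 seco-A hydroxylactam (rings B, C, D, oxirane and macrocycle closed), via ketoamide 33 (not isolated)
Conditions: [PtH(PMe2OH){(PMe2O)2H}] (5 mol %), EtOH/H2O, 70 °C
Reagents that add atoms: water, O
Why: Neutral platinum-catalysed nitrile hydration gives the primary β-ketoamide, whose nitrogen adds to the 1,4-related benzyl ketone (5-exo-trig carbinolamide formation); the reversible addition lets the new carbinol carbon settle in the configuration that the cyclophane bridge accommodates, and the acyl lactam rests as its hydrogen-bonded enol.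

Step 27
Reactants: 34 seco-A hydroxylactam
Product: 36 pyrrospirone O, via cyclohexene 35 (not isolated)
Conditions: second-generation Hoveyda–Grubbs catalyst (10 mol %), toluene (2 mM), 80 °C, Ar sparge; evaporate; then Mn(dpm)3 (20 mol %), PhSiH3, tBuOOH, iPrOH, 23 °C
Reagents that add atoms: none
Why: The ruthenium alkylidene loads on the monosubstituted alkene of the butenyl arm and closes onto the isopropenyl group by [2+2] cycloaddition and cycloreversion with loss of ethene (ring-closing olefin metathesis; the closest known type is trisubstituted cyclohexene formation from a 1,7-diene), after which a manganese hydride made from Mn(dpm)3 and PhSiH3 gives a hydrogen atom to the CH end of the new alkene and the tertiary radical takes a second one (metal-hydride hydrogen-atom-transfer hydrogenation). Ring A is the only ring closed, a six-membered carbocycle made by joining the inner alkene carbons of a 1,7-diene whose tether contains the B-ring bond between the fusion methine and the quaternary carbon. Closure should be fast because the two arms are trans on ring B, hence diequatorial and gauche, and the quaternary carbon adds a Thorpe–Ingold effect. The one new stereocentre, the methyl-bearing carbon next to the fusion methine, is set at the radical stage under product-like control: an axial methyl would be 1,3-diaxial to the angular methyl, so the equatorial, natural epimer is expected, whereas surface hydrogenation from the open lower face would give the axial epimer. No chemoselectivity problem should arise, since 34 holds only these two C=C bonds besides the hydrogen-bonded enol, the radical is not adjacent to the oxirane, and both catalysts tolerate carbinolamide, lactam and aryl ether groups.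

Compound list
1 | methyl (S)-3-hydroxy-2-methylpropanoate | C[C@@H](CO)C(=O)OC | starting material
2 | methyl (S)-3-[(tert-butyldimethylsilyl)oxy]-2-methylpropanoate | C[C@@H](CO[Si](C)(C)C(C)(C)C)C(=O)OC | intermediate
3 | (S)-3-[(tert-butyldimethylsilyl)oxy]-2-methylpropanal | C[C@@H](CO[Si](C)(C)C(C)(C)C)C=O | intermediate
4 | (R)-tert-butyldimethyl[(2-methylbut-3-en-1-yl)oxy]silane | C[C@@H](CO[Si](C)(C)C(C)(C)C)C=C | intermediate
5 | (R)-2-methylbut-3-en-1-ol | C[C@@H](CO)C=C | intermediate
6 | 2-(4-iodophenyl)acetic acid | OC(=O)Cc1ccc(I)cc1 | starting material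
7 | 2-(4-iodophenyl)-N-methoxy-N-methylacetamide | CON(C)C(=O)Cc1ccc(I)cc1 | intermediate
8 | hydroxy(tosyloxy)iodane of 7 | CON(C)C(=O)Cc1ccc(cc1)I(O)OS(=O)(=O)c1ccc(C)cc1 | intermediate
9 | {4-[2-(methoxy(methyl)amino)-2-oxoethyl]phenyl}(2,4,6-trimethoxyphenyl)iodonium tosylate | CON(C)C(=O)Cc1ccc(cc1)[I+]c1c(OC)cc(OC)cc1OC.Cc1ccc(cc1)S(=O)(=O)[O-] | intermediate
10 | (R)-5-(hydroxymethyl)furan-2(5H)-one | O=C1C=C[C@H](CO)O1 | starting material
11 | (R)-5-{[(tert-butyldimethylsilyl)oxy]methyl}furan-2(5H)-one | O=C1C=C[C@H](CO[Si](C)(C)C(C)(C)C)O1 | intermediate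
12 | (4S,5R)-5-{[(tert-butyldimethylsilyl)oxy]methyl}-4-(prop-1-en-2-yl)dihydrofuran-2(3H)-one | O=C1C[C@@H](C(C)=C)[C@H](CO[Si](C)(C)C(C)(C)C)O1 | intermediate
13 | (3R,4S,5R)-3-methyl analogue of 12 | O=C1[C@H](C)[C@@H](C(C)=C)[C@H](CO[Si](C)(C)C(C)(C)C)O1 | intermediate
14 | (R)-2-methylbut-3-en-1-yl trifluoromethanesulfonate | C[C@@H](COS(=O)(=O)C(F)(F)F)C=C | intermediate
15 | (3R,4R,5R)-quaternary lactone (methyl cis, butenyl arm trans to isopropenyl) | O=C1[C@](C)(C[C@H](C)C=C)[C@@H](C(C)=C)[C@H](CO[Si](C)(C)C(C)(C)C)O1 | intermediate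
16 | lactol of 15 | OC1[C@](C)(C[C@H](C)C=C)[C@@H](C(C)=C)[C@H](CO[Si](C)(C)C(C)(C)C)O1 | intermediate
17 | hydroxy (E)-enoate | CCOC(=O)/C(C)=C/[C@](C)(C[C@H](C)C=C)[C@@H](C(C)=C)[C@@H](O)CO[Si](C)(C)C(C)(C)C | intermediate
18 | allylic alcohol diol | OC/C(C)=C/[C@](C)(C[C@H](C)C=C)[C@@H](C(C)=C)[C@@H](O)CO[Si](C)(C)C(C)(C)C | intermediate
19 | hydroxy (E)-enal | O=C/C(C)=C/[C@](C)(C[C@H](C)C=C)[C@@H](C(C)=C)[C@@H](O)CO[Si](C)(C)C(C)(C)C | intermediate
20 | (2Z,4E)-dienol | C/C=C\C(C)=C\[C@](C)(C[C@H](C)C=C)[C@@H](C(C)=C)[C@@H](O)CO[Si](C)(C)C(C)(C)C | intermediate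
21 | aryl ether of 20 | C/C=C\C(C)=C\[C@](C)(C[C@H](C)C=C)[C@@H](C(C)=C)[C@@H](Oc1ccc(CC(=O)N(C)OC)cc1)CO[Si](C)(C)C(C)(C)C | intermediate
22 | primary alcohol | C/C=C\C(C)=C\[C@](C)(C[C@H](C)C=C)[C@@H](C(C)=C)[C@@H](Oc1ccc(CC(=O)N(C)OC)cc1)CO | intermediate
23 | α-aryloxy aldehyde | C/C=C\C(C)=C\[C@](C)(C[C@H](C)C=C)[C@@H](C(C)=C)[C@@H](Oc1ccc(CC(=O)N(C)OC)cc1)C=O | intermediate
24 | trienal | C/C=C\C(C)=C\[C@](C)(C[C@H](C)C=C)[C@@H](C(C)=C)[C@@H](Oc1ccc(CC(=O)N(C)OC)cc1)/C=C/C=O | intermediate
25 | trans-fused B/C hydrindene aldehyde | C=C(C)[C@H]1[C@@H](Oc2ccc(CC(=O)N(C)OC)cc2)[C@@H]3[C@@H](C=O)[C@H](C)C=C(C)[C@H]3[C@]1(C)C[C@H](C)C=C | intermediate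
26 | trans-diaxial bromohydrin | C=C(C)[C@H]1[C@@H](Oc2ccc(CC(=O)N(C)OC)cc2)[C@@H]3[C@@H](C=O)[C@H](C)[C@H](Br)[C@@](C)(O)[C@H]3[C@]1(C)C[C@H](C)C=C | intermediate
27 | epoxy aldehyde | C=C(C)[C@H]1[C@@H](Oc2ccc(CC(=O)N(C)OC)cc2)[C@@H]3[C@@H](C=O)[C@H](C)[C@H]4O[C@@]4(C)[C@H]3[C@]1(C)C[C@H](C)C=C | intermediate
28 | β-(trimethylsilyloxy)nitrile | C=C(C)[C@H]1[C@@H](Oc2ccc(CC(=O)N(C)OC)cc2)[C@@H]3[C@@H](C(CC#N)O[Si](C)(C)C)[C@H](C)[C@H]4O[C@@]4(C)[C@H]3[C@]1(C)C[C@H](C)C=C | intermediate
29 | silyl ether chloroketone | C=C(C)[C@H]1[C@@H](Oc2ccc(CC(=O)CCl)cc2)[C@@H]3[C@@H](C(CC#N)O[Si](C)(C)C)[C@H](C)[C@H]4O[C@@]4(C)[C@H]3[C@]1(C)C[C@H](C)C=C | intermediate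
30 | β-hydroxynitrile aryl chloromethyl ketone | C=C(C)[C@H]1[C@@H](Oc2ccc(CC(=O)CCl)cc2)[C@@H]3[C@@H](C(O)CC#N)[C@H](C)[C@H]4O[C@@]4(C)[C@H]3[C@]1(C)C[C@H](C)C=C | intermediate
31 | β-ketonitrile aryl chloromethyl ketone | C=C(C)[C@H]1[C@@H](Oc2ccc(CC(=O)CCl)cc2)[C@@H]3[C@@H](C(=O)CC#N)[C@H](C)[C@H]4O[C@@]4(C)[C@H]3[C@]1(C)C[C@H](C)C=C | intermediate
32 | paracyclophane 2-cyano-1,4-diketone | C=C(C)[C@H]1[C@H]2Oc3ccc(cc3)CC(=O)CC(C#N)C(=O)[C@H]4[C@H](C)[C@H]5O[C@@]5(C)[C@H]([C@H]24)[C@]1(C)C[C@H](C)C=C | intermediate
33 | paracyclophane ketoamide | C=C(C)[C@H]1[C@H]2Oc3ccc(cc3)CC(=O)CC(C(N)=O)C(=O)[C@H]4[C@H](C)[C@H]5O[C@@]5(C)[C@H]([C@H]24)[C@]1(C)C[C@H](C)C=C | intermediate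
34 | seco-A hydroxylactam | C=C(C)[C@H]1[C@H]2Oc3ccc(cc3)C[C@]3(O)C/C(=C(/O)[C@H]4[C@H](C)[C@H]5O[C@@]5(C)[C@H]([C@H]24)[C@]1(C)C[C@H](C)C=C)C(=O)N3 | intermediate
35 | ring A cyclohexene | C[C@@H]1C=C(C)[C@H]2[C@H]3Oc4ccc(cc4)C[C@]4(O)C/C(=C(/O)[C@H]5[C@H](C)[C@H]6O[C@@]6(C)[C@H]([C@H]35)[C@]2(C)C1)C(=O)N4 | intermediate
36 | pyrrospirone O | C[C@@H]1C[C@H](C)[C@H]2[C@H]3Oc4ccc(cc4)C[C@]4(O)C/C(=C(/O)[C@H]5[C@H](C)[C@H]6O[C@@]6(C)[C@H]([C@H]35)[C@]2(C)C1)C(=O)N4 | target

Total step count: 27. Longest linear sequence: 22 steps (1 to 36 through steps 1–4 and 10–27).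

Steps most likely to fail

Step 20. The inside (Z) methyl slows the cycloaddition. Lewis-acid-induced Z to E isomerisation of the diene, a 1,5-hydrogen shift or loss of the allylic aryloxy group may therefore overtake it, and facial selectivity may erode. The fallback sets out from 24 and changes the dienophile into a cation. Trimethyl orthoformate with pyridinium tosylate should give the trienal dimethyl acetal F1. Catalytic Me3SiOTf in CH2Cl2 at −78 °C ionises it to a vinyl-oxocarbenium ion, a far stronger dienophile (ionic Diels–Alder reaction), which should give the cycloadduct dimethyl acetal F2. Pyridinium tosylate in wet acetone hydrolyses F2, and the route is rejoined at 25.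

Step 25. Strain in the 13-membered paracyclophane may let oligomerisation or O-alkylation of the enolate outrun C-alkylation. The fallback sets out from 31 and reverses the order of events. Platinum-catalysed hydration with [PtH(PMe2OH){(PMe2O)2H}] is run first and should give the primary β-ketoamide chloroketone F3. With K2CO3 in dilute MeCN the amide nitrogen can add reversibly to the benzyl ketone. This carbinolamide tether turns the C-alkylation into a five-membered ring closure that shuts ring D and the macrocycle together. The route is rejoined at 34.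

Step 27. Metathesis at the hindered isopropenyl group may be slow, and the hydrogen atom may reach the tertiary ring A radical from the open lower face, which would erode the configuration at the new methyl carbon. The fallback sets out from 35, isolated after the metathesis, and separates reduction from stereocontrol. Surface hydrogenation (H2, Pd/C, EtOAc) from the lower face should give the axial-methyl epimer F4. This is then equilibrated to the equatorial epimer by reversible hydrogen-atom abstraction at the strained tertiary C–H bond, using (Bu4N)4W10O32, bis(2,4,6-triisopropylphenyl) disulfide and 390 nm light (photocatalytic epimerisation of tertiary stereocentres). The route is rejoined at 36.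

Further compounds
F1 | step 20 | trienal dimethyl acetal | C/C=C\C(C)=C\[C@](C)(C[C@H](C)C=C)[C@@H](C(C)=C)[C@@H](Oc1ccc(CC(=O)N(C)OC)cc1)/C=C/C(OC)OC
F2 | step 20 | cycloadduct dimethyl acetal | C=C(C)[C@H]1[C@@H](Oc2ccc(CC(=O)N(C)OC)cc2)[C@@H]3[C@@H](C(OC)OC)[C@H](C)C=C(C)[C@H]3[C@]1(C)C[C@H](C)C=C
F3 | step 25 | primary β-ketoamide chloroketone | C=C(C)[C@H]1[C@@H](Oc2ccc(CC(=O)CCl)cc2)[C@@H]3[C@@H](C(=O)CC(N)=O)[C@H](C)[C@H]4O[C@@]4(C)[C@H]3[C@]1(C)C[C@H](C)C=C
F4 | step 27 | axial-methyl epimer of 36 | C[C@@H]1C[C@@H](C)[C@H]2[C@H]3Oc4ccc(cc4)C[C@]4(O)C/C(=C(/O)[C@H]5[C@H](C)[C@H]6O[C@@]6(C)[C@H]([C@H]35)[C@]2(C)C1)C(=O)N4
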